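The route rests on cutting the bond between the benzylic CH2 on C4 of the oxolane ring and C1 of the 2,4,5-trimethoxyphenyl ring. Because C4 carries, besides its ring bonds, only H and this CH2, an exocyclic C4=CH2 bond on a flat 4,5-dihydrofuran (3, with the other aryl group on C2 and an ester on C3) is its latent form. In one flask a chiral dialkylborane places H on C4 and boron on the CH2, and the B-alkyl group is coupled with the aryl bromide: the two halves are joined and C4 is set. Hydrogenation of C2=C3 from the face opposite the new benzyl group then gives the all-cis ring; ester reduction ends the route.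

Key step: step 2

Remark on the chemistry (assumption): the (10R) antipode of the borane is written as the one that delivers hydrogen to the C4 face leading to 4R; if the sense proves opposite, the (10S) antipode is used, and recrystallisation of 7 is foreseen if reagent control is incomplete.

Step 1
Reactants: 1 ethyl 3-oxo-3-(3,4,5-trimethoxyphenyl)propanoate; 2 methyl prop-2-yn-1-yl carbonate
Product: 3 ethyl 4-methylidene-2-(3,4,5-trimethoxyphenyl)-4,5-dihydrofuran-3-carboxylate
Conditions: Pd2(dba)3·CHCl3 (2.5 mol %), dppe (10 mol %), THF, 25 → 50 °C; chromatography on Et3N-deactivated silica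
Reagents that add atoms: none
Why: Palladium-catalysed [3+2] annulation of a propargylic carbonate with a 1,3-dicarbonyl compound: zerovalent palladium ionises 2 with loss of CO2, the enolate carbon of 1 attacks the central carbon of the allenylpalladium species and the enol oxygen closes on the π-allyl terminus, so the ring forms under neutral conditions with the exocyclic methylene intact and no stereocenter.

Step 2
Reactants: 3 ethyl 4-methylidene-2-(3,4,5-trimethoxyphenyl)-4,5-dihydrofuran-3-carboxylate; 4 1-bromo-2,4,5-trimethoxybenzene
Product: 6 ethyl (4R)-2-(3,4,5-trimethoxyphenyl)-4-[(2,4,5-trimethoxyphenyl)methyl]-4,5-dihydrofuran-3-carboxylate, via B-alkyl borane 5 (not isolated)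
Conditions: (10R)-10-phenyl-9-borabicyclo[3.3.2]decane (1.2 equiv), THF, 0 → 25 °C; then 4, Pd(OAc)2 (5 mol %), SPhos (10 mol %), K3PO4, H2O, THF, 60 °C
Reagents that add atoms: none
Why: The dialkylborane adds to the exocyclic C4=CH2 bond through a four-centre syn transition state, boron going to the unhindered terminal carbon and hydrogen to C4, and the primary alkyl group of 5 is then transferred with retention to the arylpalladium bromide formed from 4 and zerovalent palladium, reductive elimination forming the aryl–CH2 bond. The closest known reaction types are the asymmetric hydroboration of 1,1-disubstituted alkenes with 10-substituted 9-borabicyclo[3.3.2]decanes and the B-alkyl Suzuki–Miyaura coupling. No ring is closed. The new stereocenter C4 is set under reagent control, and the two substituents on the alkene carbon differ strongly in size (ring CH2O against the tetrasubstituted C3 that carries the ester), the case in which this borane class discriminates faces best. The step needs chemoselectivity for the exocyclic alkene over the tetrasubstituted donor–acceptor C2=C3 bond and the ester, which hindered dialkylboranes leave untouched, and 1,4-addition is excluded because the ring locks the diene s-trans. In the coupling only the primary B–CH2 group should migrate, the two secondary B–C bonds of the cage being slow to transfer.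

Step 3
Reactants: 6 ethyl (4R)-2-(3,4,5-trimethoxyphenyl)-4-[(2,4,5-trimethoxyphenyl)methyl]-4,5-dihydrofuran-3-carboxylate
Product: 7 ethyl (2R,3S,4R)-2-(3,4,5-trimethoxyphenyl)-4-[(2,4,5-trimethoxyphenyl)methyl]oxolane-3-carboxylate
Conditions: H2 (10 bar), Rh/Al2O3 (5 wt %), EtOAc, 25 °C
Reagents that add atoms: none
Why: Heterogeneous catalytic hydrogenation adds both hydrogens syn to C2=C3 from the face opposite the C4 benzyl group, so the C2 aryl group and the C3 ester end up cis to each other and to the C4 substituent (C2 and C3 set by substrate control).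

Step 4
Reactants: 7 ethyl (2R,3S,4R)-2-(3,4,5-trimethoxyphenyl)-4-[(2,4,5-trimethoxyphenyl)methyl]oxolane-3-carboxylate
Product: 8 [(2R,3R,4R)-2-(3,4,5-trimethoxyphenyl)-4-[(2,4,5-trimethoxyphenyl)methyl]oxolan-3-yl]methanol
Conditions: LiAlH4, THF, −20 → 0 °C; then H2O
Reagents that add atoms: none
Why: Hydride reduction of the ester to the primary alcohol, fast at low temperature relative to enolisation, so C3 should not epimerise and no stereocenter is touched (the C3 descriptor changes from S to R only because the priorities change).

Compound list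
1 | ethyl 3-oxo-3-(3,4,5-trimethoxyphenyl)propanoate | CCOC(=O)CC(=O)c1cc(OC)c(OC)c(OC)c1 | starting material
2 | methyl prop-2-yn-1-yl carbonate | C#CCOC(=O)OC | starting material
3 | ethyl 4-methylidene-2-(3,4,5-trimethoxyphenyl)-4,5-dihydrofuran-3-carboxylate (no stereocenter) | CCOC(=O)C1=C(c2cc(OC)c(OC)c(OC)c2)OCC1=C | intermediate
4 | 1-bromo-2,4,5-trimethoxybenzene | COc1cc(OC)c(OC)cc1Br | starting material
5 | (10R)-9-{[(3R)-4-(ethoxycarbonyl)-5-(3,4,5-trimethoxyphenyl)-2,3-dihydrofuran-3-yl]methyl}-10-phenyl-9-borabicyclo[3.3.2]decane (B-alkyl borane) | CCOC(=O)C1=C(c2cc(OC)c(OC)c(OC)c2)OC[C@@H]1CB1[C@@H]2CCC[C@@H](CCC2)[C@@H]1c1ccccc1 | intermediate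
6 | ethyl (4R)-2-(3,4,5-trimethoxyphenyl)-4-[(2,4,5-trimethoxyphenyl)methyl]-4,5-dihydrofuran-3-carboxylate | COc1cc(OC)c(OC)cc1C[C@H]1COC(c2cc(OC)c(OC)c(OC)c2)=C1C(=O)OCC | intermediate
7 | ethyl (2R,3S,4R)-2-(3,4,5-trimethoxyphenyl)-4-[(2,4,5-trimethoxyphenyl)methyl]oxolane-3-carboxylate (all three ring substituents cis) | COc1cc(OC)c(OC)cc1C[C@H]1CO[C@@H](c2cc(OC)c(OC)c(OC)c2)[C@H]1C(=O)OCC | intermediate
8 | [(2R,3R,4R)-2-(3,4,5-trimethoxyphenyl)-4-[(2,4,5-trimethoxyphenyl)methyl]oxolan-3-yl]methanol (all-cis) | COc1cc(OC)c(OC)cc1C[C@H]1CO[C@@H](c2cc(OC)c(OC)c(OC)c2)[C@H]1CO | target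

Total step count: 4
Longest linear sequence: 4 steps (1 → 3 → 6 → 7 → 8)

Steps most likely to fail

Step 2. The chiral borane may discriminate the two faces of the exocyclic alkene only partly. The hindered B-alkyl group may also transfer slowly, so that protodeboronation or β-hydride elimination competes with coupling. The fallback sets out from 4 and comes back at 6, with C4 set by catalyst control instead. Bromide 4 is converted (n-BuLi, THF, −78 °C; B(OMe)3; aqueous HCl) into (2,4,5-trimethoxyphenyl)boronic acid F1. F1 is added to commercial dimethyl itaconate in a rhodium-catalysed conjugate arylation with enantioselective protonation ([Rh(OH)(cod)]2, the BINAP antipode that gives R, 2-methoxyphenol, dioxane, 100 °C). This forms the same aryl–CH2 bond and should give dimethyl (2R)-2-[(2,4,5-trimethoxyphenyl)methyl]butanedioate F2. Saponification of the unhindered ester (LiOH, THF/H2O, 0 °C) should give (3R)-3-(methoxycarbonyl)-4-(2,4,5-trimethoxyphenyl)butanoic acid F3. LiBH4 reduction of the remaining ester and acid lactonisation should give (4R)-4-[(2,4,5-trimethoxyphenyl)methyl]oxolan-2-one F4. C-Aroylation of its enolate (LiN(SiMe3)2, THF, −78 °C; 3,4,5-trimethoxybenzoyl chloride) should give (4R)-3-(3,4,5-trimethoxybenzoyl)-4-[(2,4,5-trimethoxyphenyl)methyl]oxolan-2-one F5. HCl in EtOH at reflux opens the lactone to the ethyl ester and closes the freed primary alcohol onto the aryl ketone with loss of water, which should give 6.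

Step 3. Hydrogen uptake at the tetrasubstituted donor–acceptor C2=C3 bond may be slow, the benzylic C2–O bond may undergo hydrogenolysis once the ring is saturated, or face selectivity may be incomplete. The fallback sets out from 6 and comes back at 8. The ester is reduced first (i-Bu2AlH, CH2Cl2, −78 °C) to [(4R)-2-(3,4,5-trimethoxyphenyl)-4-[(2,4,5-trimethoxyphenyl)methyl]-4,5-dihydrofuran-3-yl]methanol F6, in which C2=C3 is an ordinary electron-rich enol ether. Homogeneous hydrogenation with [Ir(cod)(PCy3)(py)]PF6 (H2, CH2Cl2, 0 °C), again from the face opposite the C4 substituent, should then give 8 directly.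

Step 1. The exocyclic double bond may migrate into the ring (aromatisation to the 4-methylfuran) on the catalyst or during work-up, or C-propargylation may occur without ring closure. The fallback sets out from 1 and comes back at 3. C-Acylation of the magnesium enolate of 1 with chloroacetyl chloride (MgCl2, Et3N, MeCN, 0 °C) followed by ring closure through O-alkylation should give ethyl 4-oxo-2-(3,4,5-trimethoxyphenyl)-4,5-dihydrofuran-3-carboxylate F7. Methylenation of the ring ketone with the titanium methylidene generated from Cp2TiMe2 (toluene, 65 °C), a reagent that is neither basic nor acidic, should give 3.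

Further compounds
F1 | step 2 | (2,4,5-trimethoxyphenyl)boronic acid | COc1cc(OC)c(OC)cc1B(O)O
F2 | step 2 | dimethyl (2R)-2-[(2,4,5-trimethoxyphenyl)methyl]butanedioate | COc1cc(OC)c(OC)cc1C[C@H](CC(=O)OC)C(=O)OC
F3 | step 2 | (3R)-3-(methoxycarbonyl)-4-(2,4,5-trimethoxyphenyl)butanoic acid | COc1cc(OC)c(OC)cc1C[C@H](CC(=O)O)C(=O)OC
F4 | step 2 | (4R)-4-[(2,4,5-trimethoxyphenyl)methyl]oxolan-2-one | COc1cc(OC)c(OC)cc1C[C@@H]1CC(=O)OC1
F5 | step 2 | (4R)-3-(3,4,5-trimethoxybenzoyl)-4-[(2,4,5-trimethoxyphenyl)methyl]oxolan-2-one | COc1cc(OC)c(OC)cc1C[C@@H]1C(C(=O)c2cc(OC)c(OC)c(OC)c2)C(=O)OC1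
F6 | step 3 | [(4R)-2-(3,4,5-trimethoxyphenyl)-4-[(2,4,5-trimethoxyphenyl)methyl]-4,5-dihydrofuran-3-yl]methanol | COc1cc(OC)c(OC)cc1C[C@H]1COC(c2cc(OC)c(OC)c(OC)c2)=C1CO
F7 | step 1 | ethyl 4-oxo-2-(3,4,5-trimethoxyphenyl)-4,5-dihydrofuran-3-carboxylate | CCOC(=O)C1=C(c2cc(OC)c(OC)c(OC)c2)OCC1=O
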